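The meso oxolane is cut at C2–C3 and C4–C5, leaving the bis-benzylic C2–O–C5 unit as a 1,3-diaryl carbonyl ylide and C3–C4 as a cis-locked alkene. Photosensitised ring opening of a trans-2,3-diaryloxirane in the presence of maleic anhydride forms both C–C bonds in one (3+2) cycloaddition. The temporary anhydride ring fixes C3 and C4 cis and is later reduced to the two CH2OAc arms. The feature exploited is the oxolane ring oxygen flanked by two electron-rich benzylic carbons, which also lets C2 and C5 be equilibrated by acid to the aryl-trans arrangement. The precursor is an epoxide, not an oxolane.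

Key step: step 2

Remark: oxolane numbering is O1, C2/C5 (aryl-bearing), C3/C4 (CH2OAc-bearing). The target is meso (2R,3S,4R,5S): aryls mutually cis, CH2OAc groups mutually cis, each aryl trans to its neighbouring CH2OAc. Only relative configuration has to be controlled, and chiral intermediates are racemic.

Step 1
Reactants: 1 3,4-bis(benzyloxy)benzyl chloride; 2 3,4-bis(benzyloxy)benzaldehyde
Product: 4 trans-2,3-bis[3,4-bis(benzyloxy)phenyl]oxirane (racemic), via sulfonium chloride 3 (not isolated)
Conditions: tetrahydrothiophene, MeCN, rt; then 2, NaOH (powder), MeCN, 0 °C to rt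
Reagents that add atoms: none
Why: Corey–Chaykovsky epoxidation through the benzylic sulfonium ylide of 3; reversible betaine formation with this semi-stabilised ylide should give the trans-oxirane, and the basic medium protects the acid-labile electron-rich epoxide.

Step 2
Reactants: 4 trans-2,3-bis[3,4-bis(benzyloxy)phenyl]oxirane; 5 maleic anhydride
Product: 7 all-cis 4,6-bis[3,4-bis(benzyloxy)phenyl]tetrahydro-1H,3H-furo[3,4-c]furan-1,3-dione (meso), via carbonyl ylide 6 (not isolated)
Conditions: 9,10-dicyanoanthracene (5 mol %), 5 (3 equiv), MeCN–CH2Cl2, 405 nm LEDs, N2, rt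
Reagents that add atoms: none
Why: Photoexcited 9,10-dicyanoanthracene oxidises a dialkoxyaryl ring of 4, the oxirane radical cation cleaves its C–C bond and back electron transfer gives the exo,exo (W-shaped) 1,3-diaryl carbonyl ylide 6, which adds across the C=C bond of 5 in a concerted suprafacial (3+2) cycloaddition that forms C2–C3 and C4–C5 together. The closest known reaction type is the electron-transfer-sensitised carbonyl ylide cycloaddition of 2,3-diaryloxiranes with electron-poor alkenes (Huisgen 1,3-dipolar cycloaddition). The oxolane ring is closed by this intermolecular [π4s+π2s] cycloaddition, not by cyclisation of a chain, and it arises cis-fused to the anhydride ring. C3 and C4 are set cis by the five-membered ring of 5, which cannot isomerise and can only be fused cis; C2 and C5 are set mutually cis by the W geometry of 6 and cis to the anhydride by the expected endo transition state, in which the anhydride carbonyls lie under the aryl-extended ylide. The step needs only the cis C3/C4 relationship and trapping of 6 faster than its collapse back to oxirane or rearrangement to carbonyl compounds, which the ring of 5 and its use in excess secure. The endo or exo sense need not be controlled, because step 5 later equilibrates C2 and C5.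

Step 3
Reactants: 7 all-cis anhydride
Product: 8 all-cis [(2S,3S,4R,5R)-2,5-bis[3,4-bis(benzyloxy)phenyl]oxolane-3,4-diyl]dimethanol (meso)
Conditions: LiAlH4, THF, 0 °C to reflux; H2O/aq NaOH work-up
Reagents that add atoms: none
Why: Hydride reduction of a cyclic anhydride to the 1,4-diol opens the temporary ring; no stereocentre is touched, and the basic work-up avoids acid-induced capture of a benzylic cation by the new hydroxyl groups.

Step 4
Reactants: 8 all-cis diol
Product: 9 all-cis [(2S,3S,4R,5R)-2,5-bis[3,4-bis(benzyloxy)phenyl]oxolane-3,4-diyl]bis(methylene) diacetate (meso)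
Conditions: Ac2O, pyridine, DMAP (cat.), CH2Cl2, rt
Reagents that add atoms: acetic anhydride CC(=O)OC(C)=O
Why: Standard nucleophile-catalysed acylation of two primary alcohols; capping the hydroxyl groups also removes the internal nucleophiles before the acid step.

Step 5
Reactants: 9 all-cis diacetate
Product: 10 [(2R,3S,4R,5S)-2,5-bis[3,4-bis(benzyloxy)phenyl]oxolane-3,4-diyl]bis(methylene) diacetate (meso; aryls cis to each other and trans to the CH2OAc groups)
Conditions: BF3·OEt2 (0.3 equiv), CH2Cl2, −20 to 0 °C; Et3N quench
Reagents that add atoms: none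
Why: Acid-mediated epimerisation of a 2-aryloxolane by reversible ring opening to a benzylic cation stabilised by the para-benzyloxy group. With C3/C4 locked cis, the isomer with each aryl trans to its neighbouring CH2OAc is the thermodynamic sink, so both C2 and C5 should invert and no other centre changes.

Step 6
Reactants: 10 tetrabenzyl diacetate
Product: 11 [(2R,3S,4R,5S)-2,5-bis(3,4-dihydroxyphenyl)oxolane-3,4-diyl]bis(methylene) diacetate (meso; target)
Conditions: H2 (1 atm), Pd/C (10 %), EtOAc–THF, rt
Reagents that add atoms: none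
Why: Hydrogenolysis of four aryl benzyl ethers under neutral conditions; the acetates are inert, the ring benzylic ether bonds cleave far more slowly, and no stereocentre is affected.

Compound list
1 | 3,4-bis(benzyloxy)benzyl chloride | ClCc1ccc(OCc2ccccc2)c(OCc2ccccc2)c1 | starting material
2 | 3,4-bis(benzyloxy)benzaldehyde | O=Cc1ccc(OCc2ccccc2)c(OCc2ccccc2)c1 | starting material
3 | 1-[3,4-bis(benzyloxy)benzyl]tetrahydrothiophenium chloride | [Cl-].C1CC[S+](Cc2ccc(OCc3ccccc3)c(OCc3ccccc3)c2)C1 | intermediate
4 | trans-2,3-bis[3,4-bis(benzyloxy)phenyl]oxirane (racemic) | O(Cc1ccccc1)c1ccc(cc1OCc1ccccc1)[C@H]1O[C@@H]1c1ccc(OCc2ccccc2)c(OCc2ccccc2)c1 | intermediate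
5 | maleic anhydride | O=C1OC(=O)C=C1 | starting material
6 | W-shaped carbonyl ylide, [3,4-bis(benzyloxy)benzylidene]oxonium 3,4-bis(benzyloxy)benzylide | [CH-](c1ccc(OCc2ccccc2)c(OCc2ccccc2)c1)/[O+]=C/c1ccc(OCc2ccccc2)c(OCc2ccccc2)c1 | intermediate
7 | all-cis 4,6-bis[3,4-bis(benzyloxy)phenyl]tetrahydro-1H,3H-furo[3,4-c]furan-1,3-dione (meso; both aryls cis to the anhydride ring) | O=C1OC(=O)[C@@H]2[C@H]1[C@H](c1ccc(OCc3ccccc3)c(OCc3ccccc3)c1)O[C@@H]2c1ccc(OCc2ccccc2)c(OCc2ccccc2)c1 | intermediate
8 | all-cis [(2S,3S,4R,5R)-2,5-bis[3,4-bis(benzyloxy)phenyl]oxolane-3,4-diyl]dimethanol (meso) | OC[C@@H]1[C@H](CO)[C@H](c2ccc(OCc3ccccc3)c(OCc3ccccc3)c2)O[C@@H]1c1ccc(OCc2ccccc2)c(OCc2ccccc2)c1 | intermediate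
9 | all-cis [(2S,3S,4R,5R)-2,5-bis[3,4-bis(benzyloxy)phenyl]oxolane-3,4-diyl]bis(methylene) diacetate (meso) | CC(=O)OC[C@@H]1[C@H](COC(C)=O)[C@H](c2ccc(OCc3ccccc3)c(OCc3ccccc3)c2)O[C@@H]1c1ccc(OCc2ccccc2)c(OCc2ccccc2)c1 | intermediate
10 | [(2R,3S,4R,5S)-2,5-bis[3,4-bis(benzyloxy)phenyl]oxolane-3,4-diyl]bis(methylene) diacetate (meso) | CC(=O)OC[C@@H]1[C@H](COC(C)=O)[C@@H](c2ccc(OCc3ccccc3)c(OCc3ccccc3)c2)O[C@H]1c1ccc(OCc2ccccc2)c(OCc2ccccc2)c1 | intermediate
11 | [(2R,3S,4R,5S)-2,5-bis(3,4-dihydroxyphenyl)oxolane-3,4-diyl]bis(methylene) diacetate (meso) | CC(=O)OC[C@@H]1[C@H](COC(C)=O)[C@@H](c2ccc(O)c(O)c2)O[C@H]1c1ccc(O)c(O)c1 | target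

Total step count: 6
Longest linear sequence: 6 steps (from 1 or 2 to 11)

Steps most likely to fail

Step 2. The anhydride may quench the excited sensitiser or enter charge-transfer photochemistry with the electron-rich rings, the oxirane radical cation may rearrange before the ylide is trapped, or the anhydride adduct may hydrolyse on isolation. The fallback changes the dipolarophile to an alkyne and sets C3/C4 in a separate hydrogenation. It sets out from 4: the same sensitised irradiation with dimethyl acetylenedicarboxylate should give dimethyl cis-2,5-bis[3,4-bis(benzyloxy)phenyl]-2,5-dihydrofuran-3,4-dicarboxylate F1. DIBAL-H (CH2Cl2, −78 °C) should reduce it to [cis-2,5-bis[3,4-bis(benzyloxy)phenyl]-2,5-dihydrofuran-3,4-diyl]dimethanol F2. Hydroxyl-assisted hydrogenation of the tetrasubstituted alkene with [Ir(cod)(PCy3)(py)]PF6 and H2 in CH2Cl2, from the face opposite the two aryl groups, should give the all-cis diol, and the route is rejoined at 8.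

Step 5. The benzylic cation may be captured irreversibly by the other aryl ring (Friedel–Crafts closure to an aryltetralin), may lose a proton, or equilibration may stall at the mono-epimer. The fallback moves the equilibration to the free-phenol stage, where ionisation through a para-quinone methide needs only trace acid. It sets out from 9: hydrogenolysis (H2, Pd/C, EtOAc–THF) should give all-cis [(2S,3S,4R,5R)-2,5-bis(3,4-dihydroxyphenyl)oxolane-3,4-diyl]bis(methylene) diacetate F3. Brief treatment with 1 % CF3CO2H in CH2Cl2–MeCN at rt should then invert C2 and C5 to the thermodynamic arrangement, and the route is rejoined at 11.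

Step 6. Over-reduction may cleave the bis-benzylic ring C–O bonds once the catechols are unveiled. The fallback replaces hydrogenolysis by Lewis-acid debenzylation: from 10, BCl3 with pentamethylbenzene as non-basic cation scavenger (CH2Cl2, −78 °C) should remove the four benzyl groups and give 11 directly. This fallback makes no new compound (F0).

Further compounds
F1 | step 2 | dimethyl cis-2,5-bis[3,4-bis(benzyloxy)phenyl]-2,5-dihydrofuran-3,4-dicarboxylate | COC(=O)C1=C(C(=O)OC)[C@@H](c2ccc(OCc3ccccc3)c(OCc3ccccc3)c2)O[C@H]1c1ccc(OCc2ccccc2)c(OCc2ccccc2)c1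
F2 | step 2 | [cis-2,5-bis[3,4-bis(benzyloxy)phenyl]-2,5-dihydrofuran-3,4-diyl]dimethanol | OCC1=C(CO)[C@@H](c2ccc(OCc3ccccc3)c(OCc3ccccc3)c2)O[C@H]1c1ccc(OCc2ccccc2)c(OCc2ccccc2)c1
F3 | step 5 | all-cis [(2S,3S,4R,5R)-2,5-bis(3,4-dihydroxyphenyl)oxolane-3,4-diyl]bis(methylene) diacetate | CC(=O)OC[C@@H]1[C@H](COC(C)=O)[C@H](c2ccc(O)c(O)c2)O[C@@H]1c1ccc(O)c(O)c1
F0 | step 6 | none | none
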